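The earlier runs and the new flask were generated by integration for an exercise.

The meeting began from the reading time, 12 h, and what that time means in flasks that share their proportions of coupling partner and catalyst but differ in charge.

in all of them: catalyst 0.59 mol%
- green: starting material 9.9 mM; coupling partner 1.8 equiv; run made earlier
- red: starting material 24 mM; coupling partner 1.8 equiv; run made earlier
- north-east: starting material 80 mM; coupling partner 1.80 equiv; time 12 h
- south: starting material 15 mM; coupling partner 1.80 equiv; time 12 h
- north-west: starting material 8.0 mM; coupling partner 1.80 equiv; time 12 h
- east: starting material 10 mM; coupling partner 1.80 equiv; time 12 h
- south-west: starting material 29 mM; coupling partner 1.80 equiv; time 12 h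

| run | time / h | intermediate / % | target / % | starting material / % |
|---|---|---|---|---|
| green | 3.00 | 26.8 | 0.1 | 73.1 |
| green | 6.00 | 45.8 | 0.1 | 53.0 |
| green | 10.0 | 64.5 | 1.1 | 34.8 |
| green | 12.0 | 70.0 | 0.9 | 28.2 |
| red | 1.00 | 22.6 | 0.1 | 78.1 |
| red | 2.00 | 39.0 | 0.6 | 59.8 |
| red | 5.00 | 68.3 | 3.5 | 27.7 |
| red | 12.0 | 81.6 | 10.3 | 5.2 |

(readings scatter by 0.3 percentage points)

- percent here means starting material units held: one side product counts as two
- steps under discussion: starting material + target -> side product; starting material + catalyst -> catalyst + intermediate; coupling partner + catalyst + intermediate -> catalyst + target; target <-> isomer of the product

* the flasks put in order of amount of intermediate, in percent of the starting material charged, best first, at 12 h (north-east / south / north-west / east / south-west)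
* the same order at 4.0 d (north-east / south / north-west / east / south-west)
* the amount of intermediate, in percent of the starting material charged of the flask you put first, at 12 h
* the amount of intermediate, in percent of the starting material charged of the flask you put last, at 12 h

I proposed comparing two rates at one moment. Read from the last points, the pseudo-first-order making constant of starting material was 0.246 h⁻¹ in the red run and 0.105 h⁻¹ in the green run. Their ratio, 2.34, stands near the ratio of charges, 2.42, as expected if making follows the catalyst, which grows with the charge at fixed loading.

For the using step I took what the red run held in neither starting material nor intermediate at 12.0 h, 13.2%. I divided it by the area under its intermediate curve, 7.28 h, which gives a using constant of 0.0181 h⁻¹. This step needs both catalyst and coupling partner, so I expected it to grow with the square of the charge.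

Dividing gives 13.6 for the red run. I named this the clock ratio, the making constant over the using constant: it compares the two rates at the moment when starting material and intermediate stand equal. With equivalents and loading fixed I reckoned it to fall in proportion to the charge, to 4.07 in north-east and 21.7 in south.

A colleague asked how the comparison drifts. I answered that starting material then shrinks while intermediate grows, so intermediate peaks when the rates meet. With coupling partner taken as charged, that time is the logarithm of the clock ratio over the difference of the constants: 2.27 h in north-east, 21.0 h in south. So I expected north-east to be past its peak at the reading and south still short of it.

The forecast was then tabled: south > south-west > east > north-west > north-east at 12 h, from 81% down to 23%, and north-west > east > south > south-west > north-east at 4.0 d, where it held that “decay dominates and the most dilute flask leads”.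

The flasks gave south > south-west > east > north-west > north-east at 12 h, from 80.4% down to 19.7%, and north-west > east > south > south-west > north-east at 4.0 d.

    starting material + target → side product (k = 0.200 M⁻¹ h⁻¹)
    starting material + catalyst → catalyst + intermediate (k = 1800 M⁻¹ h⁻¹)
    coupling partner + catalyst + intermediate → catalyst + target (k = 3200 M⁻² h⁻¹)
    target ⇌ isomer of the product (K = 1.90, k = 0.0800 h⁻¹)

In north-east, whose clock ratio was reckoned at 4.07, intermediate was being made 4.43 times faster than it was used up at 0.814 h, each step taken net, yet at 12.0 h starting material stood at 0% and intermediate at 19.7%. In south, whose clock ratio was reckoned at 21.7, the half-life of starting material by the making step alone, other concentrations as charged, is 4.4 h, and at 12.0 h starting material still stood at 14.8% with intermediate at 80.4%.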